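**Retrosynthetic overview**

- Feature: in ring A (the central benzene) C1 bears the butyryl carbonyl, the oxygen-bearing carbons C2, C4 and C6 lie ortho, para and ortho to it, and C3 and C5 carry the two CH2 bridges. Each aryl C–O bond is therefore traced back to a ketone-activated C–F bond, and each carbon substituent to a C–H that lies between two fluorines.
- Disconnections: (a) the two CH2–C bonds to rings B and C, cut to tris(benzyloxy)benzyl cations from two CH2OMe arms plus acetyl- and propionylfilicinic acid; (b) the three O–C(ring A) bonds, cut to a threefold SNAr of benzyloxide on the 2,4,6-trifluoro ketone; (c) the C1, C3 and C5 substituents, cut to three lithiation/electrophile cycles on 1,3,5-trifluorobenzene.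
- Rings: none is closed. Ring A is carried through from 1,3,5-trifluorobenzene; rings B and C come from two acylphloroglucinols by dearomatising gem-dimethylation and are attached to ring A one after the other, before debenzylation.

Key step: step 5

Remark: the two CH2OMe arms of the key-step product are equivalent, so the first coupling cannot tell them apart and is run with that bis-ether in excess. The order of fluoride loss in the key step (para first) is assumed and has no bearing on the product.
Remark: step 5 consumes three benzyloxide units per molecule of ketone 10. Reactant 11 accounts for the first; the second and third are entered under the reagents of that step as further benzyl alcohol and as the sodium benzyloxide made from it with NaH.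
Remark: the filicinic rings are written in the dienol tautomer of the target SMILES. The target has no stereocentre, and the one carbinol centre of the route is racemic and removed by oxidation.

**Route**

Step 1
Reactants: 1 1,3,5-trifluorobenzene; 2 chloromethyl methyl ether
Product: 4 1,3,5-trifluoro-2-(methoxymethyl)benzene, via aryllithium 3 (not isolated)
Conditions: n-BuLi (1.0 equiv), THF, −78 °C; then 2 (1.1 equiv), −78 °C → rt
Reagents that add atoms: none
Why: Ortho-lithiation of a C–H flanked by two fluorines (the aryllithium does not lose LiF at −78 °C) followed by SN2 alkylation with the α-chloro ether installs the first CH2OMe arm.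

Step 2
Reactants: 4 1,3,5-trifluoro-2-(methoxymethyl)benzene; 2 chloromethyl methyl ether
Product: 6 1,3,5-trifluoro-2,4-bis(methoxymethyl)benzene, via aryllithium 5 (not isolated)
Conditions: n-BuLi (1.05 equiv), THF, −78 °C; then 2 (1.2 equiv), −78 °C → rt
Reagents that add atoms: none
Why: The two remaining ring hydrogens are equivalent and each again lies between two fluorines, so a second ortho-lithiation/alkylation has no regiochemical choice, the benzylic ether protons being far less acidic than the ring C–H.

Step 3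
Reactants: 6 1,3,5-trifluoro-2,4-bis(methoxymethyl)benzene; 7 butanal
Product: 9 rac-1-[2,4,6-trifluoro-3,5-bis(methoxymethyl)phenyl]butan-1-ol, via aryllithium 8 (not isolated)
Conditions: n-BuLi (1.05 equiv), THF, −78 °C; then 7 (1.3 equiv), −78 → 0 °C; H2O
Reagents that add atoms: none
Why: The last ring C–H is lithiated in the same way and the aryllithium should add 1,2 to the aldehyde faster than it enolises it at −78 °C; the carbinol centre forms racemic and is erased in step 4.

Step 4
Reactants: 9 rac-1-[2,4,6-trifluoro-3,5-bis(methoxymethyl)phenyl]butan-1-ol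
Product: 10 1-[2,4,6-trifluoro-3,5-bis(methoxymethyl)phenyl]butan-1-one
Conditions: DMP (1.3 equiv), CH2Cl2, 0 °C → rt
Reagents that add atoms: none
Why: Dess–Martin oxidation of a secondary benzylic alcohol to the aryl ketone under neutral conditions that leave aryl fluorides and benzylic methyl ethers untouched.

Step 5
Reactants: 10 1-[2,4,6-trifluoro-3,5-bis(methoxymethyl)phenyl]butan-1-one; 11 benzyl alcohol
Product: 15 1-[2,4,6-tris(benzyloxy)-3,5-bis(methoxymethyl)phenyl]butan-1-one, via sodium benzyloxide 12 (not isolated), via para-monoether 13 (not isolated), via ortho-para-diether 14 (not isolated)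
Conditions: 11 (8 equiv), NaH (4 equiv), THF, 0 °C; then 10 (1 equiv), 0 → 65 °C, strictly anhydrous
Reagents that add atoms: benzyl alcohol, OCc1ccccc1; sodium benzyloxide, [Na+].[O-]Cc1ccccc1
Why: Each fluorine-bearing carbon (C4 first, then C2 and C6) is attacked by benzyloxide to give a Meisenheimer anion whose charge sits on C1, C3 and C5 and is taken up by the butyryl carbonyl at C1, and fluoride then departs (addition–elimination, SNAr). The closest known reaction type is alkoxide displacement of fluoride ortho and para to an aryl ketone, together with exhaustive alkoxylation of 1,3,5-trifluoroarenes. No ring is closed and no stereocentre is formed. The step needs complete threefold substitution in preference to chemistry at the carbonyl: each benzyloxy group that enters sits meta to the fluorides still present and so does not feed electron density onto their ipso carbons, hemiketal formation at the doubly ortho-flanked ketone is reversible whereas fluoride loss is not, and the surplus of free benzyl alcohol should keep the ketone largely un-enolised so that it goes on activating the ring. Water is excluded because hydroxide would give a phenoxide that shuts down further substitution.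

Step 6
Reactants: 16 2,4,6-trihydroxyacetophenone
Product: 18 2-acetyl-3,5-dihydroxy-6,6-dimethylcyclohexa-2,4-dien-1-one (acetylfilicinic acid), via monomethyl ketone 17 (not isolated)
Conditions: NaOMe (3 equiv), MeI (2.2 equiv), MeOH, 0 °C → rt
Reagents that add atoms: iodomethane, CI
Why: Base-mediated C-methylation of the phloroglucinol anion, in which the second methyl enters the carbon already methylated with loss of aromaticity (dearomatising alkylation) to give the gem-dimethyl β-triketone, to be separated by chromatography from the 3,5-dimethyl and trimethyl congeners that form alongside.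

Step 7
Reactants: 19 2,4,6-trihydroxypropiophenone
Product: 21 3,5-dihydroxy-6,6-dimethyl-2-propanoylcyclohexa-2,4-dien-1-one (propionylfilicinic acid), via monomethyl ketone 20 (not isolated)
Conditions: NaOMe (3 equiv), MeI (2.2 equiv), MeOH, 0 °C → rt
Reagents that add atoms: iodomethane, CI
Why: The same dearomatising gem-dimethylation as in step 6, applied to the propionyl homologue and purified in the same way.

Step 8
Reactants: 15 1-[2,4,6-tris(benzyloxy)-3,5-bis(methoxymethyl)phenyl]butan-1-one; 18 acetylfilicinic acid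
Product: 22 1-[3-[(3-acetyl-2,6-dihydroxy-5,5-dimethyl-4-oxocyclohexa-2,6-dien-1-yl)methyl]-2,4,6-tris(benzyloxy)-5-(methoxymethyl)phenyl]butan-1-one
Conditions: 15 (3 equiv), 18 (1 equiv), BF3·OEt2 (0.3 equiv), CH2Cl2, −78 → −30 °C; surplus 15 recovered by chromatography and recycled
Reagents that add atoms: none
Why: Lewis acid-mediated SN1 benzylation of a cyclic β-triketone (Friedel–Crafts-type alkylation at an enol carbon), in which BF3 ionises one CH2OMe arm to a benzylic cation stabilised by two ortho and one para benzyloxy oxygens, the only unsubstituted ring carbon of 18 captures it while O-alkylation reverts under the acid, and the excess of 15 is what should hold the reaction at mono-coupling.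

Step 9
Reactants: 22 mono-coupled methyl ether from step 8; 21 propionylfilicinic acid
Product: 23 1-[3-[(3-acetyl-2,6-dihydroxy-5,5-dimethyl-4-oxocyclohexa-2,6-dien-1-yl)methyl]-2,4,6-tris(benzyloxy)-5-[(2,6-dihydroxy-5,5-dimethyl-4-oxo-3-propanoylcyclohexa-2,6-dien-1-yl)methyl]phenyl]butan-1-one
Conditions: 21 (1.5 equiv), BF3·OEt2 (0.3 equiv), CH2Cl2, −78 → −30 °C
Reagents that add atoms: none
Why: The same cation-forming benzylation now uses the remaining CH2OMe arm; the acetylfilicinic ring of 22 has no free ring carbon left, and the low temperature should keep the bridge already made from re-ionising, so the two acyl units should not exchange.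

Step 10
Reactants: 23 tri-O-benzyl ether of the target
Product: 24 1-[3-[(3-acetyl-2,6-dihydroxy-5,5-dimethyl-4-oxocyclohexa-2,6-dien-1-yl)methyl]-5-[(2,6-dihydroxy-5,5-dimethyl-4-oxo-3-propanoylcyclohexa-2,6-dien-1-yl)methyl]-2,4,6-trihydroxyphenyl]butan-1-one (CNP0325527.0)
Conditions: H2 (1 atm), 10% Pd/C, EtOAc, rt
Reagents that add atoms: none
Why: Hydrogenolysis of the three aryl benzyl ethers over Pd/C in a neutral medium, in which the hydrogen-bonded aryl ketone, the vinylogous-acid enol systems of rings B and C and the CH2 bridges are expected to survive and base-induced exchange of the bridges is avoided.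

**Compound list**

1 | 1,3,5-trifluorobenzene | Fc1cc(F)cc(F)c1 | starting material
2 | chloromethyl methyl ether | COCCl | starting material
3 | (2,4,6-trifluorophenyl)lithium | [Li]c1c(F)cc(F)cc1F | intermediate
4 | 1,3,5-trifluoro-2-(methoxymethyl)benzene | COCc1c(F)cc(F)cc1F | intermediate
5 | [2,4,6-trifluoro-3-(methoxymethyl)phenyl]lithium | [Li]c1c(F)cc(F)c(COC)c1F | intermediate
6 | 1,3,5-trifluoro-2,4-bis(methoxymethyl)benzene | COCc1c(F)cc(F)c(COC)c1F | intermediate
7 | butanal | CCCC=O | starting material
8 | [2,4,6-trifluoro-3,5-bis(methoxymethyl)phenyl]lithium | [Li]c1c(F)c(COC)c(F)c(COC)c1F | intermediate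
9 | rac-1-[2,4,6-trifluoro-3,5-bis(methoxymethyl)phenyl]butan-1-ol | CCCC(O)c1c(F)c(COC)c(F)c(COC)c1F | intermediate
10 | 1-[2,4,6-trifluoro-3,5-bis(methoxymethyl)phenyl]butan-1-one | CCCC(=O)c1c(F)c(COC)c(F)c(COC)c1F | intermediate
11 | benzyl alcohol | OCc1ccccc1 | starting material
12 | sodium benzyloxide | [Na+].[O-]Cc1ccccc1 | intermediate
13 | 1-[4-(benzyloxy)-2,6-difluoro-3,5-bis(methoxymethyl)phenyl]butan-1-one | CCCC(=O)c1c(F)c(COC)c(OCc2ccccc2)c(COC)c1F | intermediate
14 | 1-[2,4-bis(benzyloxy)-6-fluoro-3,5-bis(methoxymethyl)phenyl]butan-1-one | CCCC(=O)c1c(OCc2ccccc2)c(COC)c(OCc2ccccc2)c(COC)c1F | intermediate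
15 | 1-[2,4,6-tris(benzyloxy)-3,5-bis(methoxymethyl)phenyl]butan-1-one | CCCC(=O)c1c(OCc2ccccc2)c(COC)c(OCc2ccccc2)c(COC)c1OCc1ccccc1 | intermediate
16 | 2,4,6-trihydroxyacetophenone | CC(=O)c1c(O)cc(O)cc1O | starting material
17 | 1-(2,4,6-trihydroxy-3-methylphenyl)ethan-1-one | CC(=O)c1c(O)cc(O)c(C)c1O | intermediate
18 | 2-acetyl-3,5-dihydroxy-6,6-dimethylcyclohexa-2,4-dien-1-one (acetylfilicinic acid) | CC(=O)C1=C(O)C=C(O)C(C)(C)C1=O | intermediate
19 | 2,4,6-trihydroxypropiophenone | CCC(=O)c1c(O)cc(O)cc1O | starting material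
20 | 1-(2,4,6-trihydroxy-3-methylphenyl)propan-1-one | CCC(=O)c1c(O)cc(O)c(C)c1O | intermediate
21 | 3,5-dihydroxy-6,6-dimethyl-2-propanoylcyclohexa-2,4-dien-1-one (propionylfilicinic acid) | CCC(=O)C1=C(O)C=C(O)C(C)(C)C1=O | intermediate
22 | 1-[3-[(3-acetyl-2,6-dihydroxy-5,5-dimethyl-4-oxocyclohexa-2,6-dien-1-yl)methyl]-2,4,6-tris(benzyloxy)-5-(methoxymethyl)phenyl]butan-1-one | CCCC(=O)c1c(OCc2ccccc2)c(CC2=C(O)C(C)(C)C(=O)C(C(C)=O)=C2O)c(OCc2ccccc2)c(COC)c1OCc1ccccc1 | intermediate
23 | 1-[3-[(3-acetyl-2,6-dihydroxy-5,5-dimethyl-4-oxocyclohexa-2,6-dien-1-yl)methyl]-2,4,6-tris(benzyloxy)-5-[(2,6-dihydroxy-5,5-dimethyl-4-oxo-3-propanoylcyclohexa-2,6-dien-1-yl)methyl]phenyl]butan-1-one | CCCC(=O)c1c(OCc2ccccc2)c(CC2=C(O)C(C)(C)C(=O)C(C(C)=O)=C2O)c(OCc2ccccc2)c(CC2=C(O)C(C)(C)C(=O)C(C(=O)CC)=C2O)c1OCc1ccccc1 | intermediate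
24 | 1-[3-[(3-acetyl-2,6-dihydroxy-5,5-dimethyl-4-oxocyclohexa-2,6-dien-1-yl)methyl]-5-[(2,6-dihydroxy-5,5-dimethyl-4-oxo-3-propanoylcyclohexa-2,6-dien-1-yl)methyl]-2,4,6-trihydroxyphenyl]butan-1-one (CNP0325527.0) | CCCC(=O)c1c(O)c(CC2=C(O)C(C)(C)C(=O)C(C(C)=O)=C2O)c(O)c(CC2=C(O)C(C)(C)C(=O)C(C(=O)CC)=C2O)c1O | target

**Step count and risks**

Total step count: 10. Longest linear sequence: 8 steps (steps 1, 2, 3, 4, 5, 8, 9, 10); steps 6 and 7 are side branches.

Steps most likely to fail:

1. Step 5. The sequence may stall after one or two displacements, because enolisation of the butyryl group or its twisting out of the ring plane between growing ortho substituents withdraws the activation. Hydride transfer from benzyloxide to the ketone may also compete at the temperature needed for the last fluoride. The fallback sets out from 6 and returns at 15. Lithiation of 6 to aryllithium 8 as in step 3 and quench with DMF should give 2,4,6-trifluoro-3,5-bis(methoxymethyl)benzaldehyde F1. Its formyl group stays coplanar with the ring and cannot enolise, so sodium benzyloxide 12 in THF at 0 °C to rt should replace the fluorides in turn. This should pass through 4-(benzyloxy)-2,6-difluoro-3,5-bis(methoxymethyl)benzaldehyde F2 and 2,4-bis(benzyloxy)-6-fluoro-3,5-bis(methoxymethyl)benzaldehyde F3 to 2,4,6-tris(benzyloxy)-3,5-bis(methoxymethyl)benzaldehyde F4. Addition of n-PrMgBr in THF at 0 °C should give rac-1-[2,4,6-tris(benzyloxy)-3,5-bis(methoxymethyl)phenyl]butan-1-ol F5, and DMP oxidation in CH2Cl2 returns ketone 15.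

2. Step 8. Both equivalent arms may ionise without discrimination, so double coupling competes with mono-coupling and material is lost in recycling the excess bis-ether. The fallback sets out from 4 and returns at 23, with the two arms made different.
   - Aryllithium 5, generated as in step 2, is quenched with (triisopropylsiloxy)methyl chloride to give triisopropyl{[2,4,6-trifluoro-3-(methoxymethyl)phenyl]methoxy}silane F6.
   - Lithiation with n-BuLi at −78 °C gives {2,4,6-trifluoro-3-(methoxymethyl)-5-[(triisopropylsilyloxy)methyl]phenyl}lithium F7, and butanal 7 converts it into rac-1-{2,4,6-trifluoro-3-(methoxymethyl)-5-[(triisopropylsilyloxy)methyl]phenyl}butan-1-ol F8.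
   - DMP oxidation gives 1-{2,4,6-trifluoro-3-(methoxymethyl)-5-[(triisopropylsilyloxy)methyl]phenyl}butan-1-one F9.
   - Sodium benzyloxide 12 under the conditions of step 5 (the hindered silyl ether should tolerate alkoxide) should lead through 1-{4-(benzyloxy)-2,6-difluoro-3-(methoxymethyl)-5-[(triisopropylsilyloxy)methyl]phenyl}butan-1-one F10 and 1-{2,4-bis(benzyloxy)-6-fluoro-3-(methoxymethyl)-5-[(triisopropylsilyloxy)methyl]phenyl}butan-1-one F11 to 1-{2,4,6-tris(benzyloxy)-3-(methoxymethyl)-5-[(triisopropylsilyloxy)methyl]phenyl}butan-1-one F12.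
   - Catalytic BF3·OEt2 at −78 °C with one equivalent of 18 should ionise only the methyl ether, since the silyl ether oxygen is shielded and weakly basic. This gives 1-{3-[(3-acetyl-2,6-dihydroxy-5,5-dimethyl-4-oxocyclohexa-2,6-dien-1-yl)methyl]-2,4,6-tris(benzyloxy)-5-[(triisopropylsilyloxy)methyl]phenyl}butan-1-one F13.
   - n-Bu4NF in THF frees 1-{3-[(3-acetyl-2,6-dihydroxy-5,5-dimethyl-4-oxocyclohexa-2,6-dien-1-yl)methyl]-2,4,6-tris(benzyloxy)-5-(hydroxymethyl)phenyl}butan-1-one F14, whose benzylic alcohol is ionised by catalytic BF3·OEt2 in the presence of 21 to give 23.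

3. Step 10. The aryl ketone or an enol double bond of rings B and C may be over-reduced, or the reaction may stop at partly benzylated material on the crowded ring. The fallback sets out from 23 and returns at 24. The benzyl ethers are cleaved without hydrogen by BCl3 with pentamethylbenzene as cation scavenger in CH2Cl2 at −78 °C, followed by aqueous work-up; no new compound lies on the way.

**Further compounds**

F1 | step 5 | 2,4,6-trifluoro-3,5-bis(methoxymethyl)benzaldehyde | O=Cc1c(F)c(COC)c(F)c(COC)c1F
F2 | step 5 | 4-(benzyloxy)-2,6-difluoro-3,5-bis(methoxymethyl)benzaldehyde | O=Cc1c(F)c(COC)c(OCc2ccccc2)c(COC)c1F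
F3 | step 5 | 2,4-bis(benzyloxy)-6-fluoro-3,5-bis(methoxymethyl)benzaldehyde | O=Cc1c(OCc2ccccc2)c(COC)c(OCc2ccccc2)c(COC)c1F
F4 | step 5 | 2,4,6-tris(benzyloxy)-3,5-bis(methoxymethyl)benzaldehyde | O=Cc1c(OCc2ccccc2)c(COC)c(OCc2ccccc2)c(COC)c1OCc1ccccc1
F5 | step 5 | rac-1-[2,4,6-tris(benzyloxy)-3,5-bis(methoxymethyl)phenyl]butan-1-ol | CCCC(O)c1c(OCc2ccccc2)c(COC)c(OCc2ccccc2)c(COC)c1OCc1ccccc1
F6 | step 8 | triisopropyl{[2,4,6-trifluoro-3-(methoxymethyl)phenyl]methoxy}silane | COCc1c(F)cc(F)c(CO[Si](C(C)C)(C(C)C)C(C)C)c1F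
F7 | step 8 | {2,4,6-trifluoro-3-(methoxymethyl)-5-[(triisopropylsilyloxy)methyl]phenyl}lithium | [Li]c1c(F)c(COC)c(F)c(CO[Si](C(C)C)(C(C)C)C(C)C)c1F
F8 | step 8 | rac-1-{2,4,6-trifluoro-3-(methoxymethyl)-5-[(triisopropylsilyloxy)methyl]phenyl}butan-1-ol | CCCC(O)c1c(F)c(COC)c(F)c(CO[Si](C(C)C)(C(C)C)C(C)C)c1F
F9 | step 8 | 1-{2,4,6-trifluoro-3-(methoxymethyl)-5-[(triisopropylsilyloxy)methyl]phenyl}butan-1-one | CCCC(=O)c1c(F)c(COC)c(F)c(CO[Si](C(C)C)(C(C)C)C(C)C)c1F
F10 | step 8 | 1-{4-(benzyloxy)-2,6-difluoro-3-(methoxymethyl)-5-[(triisopropylsilyloxy)methyl]phenyl}butan-1-one | CCCC(=O)c1c(F)c(COC)c(OCc2ccccc2)c(CO[Si](C(C)C)(C(C)C)C(C)C)c1F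
F11 | step 8 | 1-{2,4-bis(benzyloxy)-6-fluoro-3-(methoxymethyl)-5-[(triisopropylsilyloxy)methyl]phenyl}butan-1-one | CCCC(=O)c1c(OCc2ccccc2)c(COC)c(OCc2ccccc2)c(CO[Si](C(C)C)(C(C)C)C(C)C)c1F
F12 | step 8 | 1-{2,4,6-tris(benzyloxy)-3-(methoxymethyl)-5-[(triisopropylsilyloxy)methyl]phenyl}butan-1-one | CCCC(=O)c1c(OCc2ccccc2)c(COC)c(OCc2ccccc2)c(CO[Si](C(C)C)(C(C)C)C(C)C)c1OCc1ccccc1
F13 | step 8 | 1-{3-[(3-acetyl-2,6-dihydroxy-5,5-dimethyl-4-oxocyclohexa-2,6-dien-1-yl)methyl]-2,4,6-tris(benzyloxy)-5-[(triisopropylsilyloxy)methyl]phenyl}butan-1-one | CCCC(=O)c1c(OCc2ccccc2)c(CC2=C(O)C(C)(C)C(=O)C(C(C)=O)=C2O)c(OCc2ccccc2)c(CO[Si](C(C)C)(C(C)C)C(C)C)c1OCc1ccccc1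
F14 | step 8 | 1-{3-[(3-acetyl-2,6-dihydroxy-5,5-dimethyl-4-oxocyclohexa-2,6-dien-1-yl)methyl]-2,4,6-tris(benzyloxy)-5-(hydroxymethyl)phenyl}butan-1-one | CCCC(=O)c1c(OCc2ccccc2)c(CC2=C(O)C(C)(C)C(=O)C(C(C)=O)=C2O)c(OCc2ccccc2)c(CO)c1OCc1ccccc1
F0 | step 10 | none | none
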